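In a one-step world, substrate plus partner gives product and nothing else, so the product at the end of a flask equals the smaller charge, partner or the two substrates together. You asked for a quick number for the excess along the partner row, with the hunch that it sinks as partner rises.

all flasks: left-handed substrate 0.050 M; right-handed substrate 0.050 M; free catalyst 2.5 mM

| charge | partner | remark | time |
|---|---|---|---|
| alder | 0.037 M | run made earlier |  |
| ash | 0.22 M | run made earlier |  |
| delta | 0.0300 M |  | 15 h |
| theta | 0.0500 M |  | 15 h |
| alpha | 0.0600 M |  | 15 h |
| eta | 0.100 M |  | 15 h |
| zeta | 0.150 M |  | 15 h |

| run | time / h | left-handed product / % | right-handed product / % |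
|---|---|---|---|
| alder | 1.33 | 3.5 | 2.0 |
| alder | 2.50 | 6.5 | 2.9 |
| alder | 4.00 | 8.2 | 3.9 |
| alder | 8.00 | 9.9 | 4.8 |
| alder | 15.0 | 10.5 | 5.5 |
| ash | 1.33 | 21.3 | 9.5 |
| ash | 4.00 | 37.9 | 21.1 |
| ash | 8.00 | 44.1 | 29.1 |
| ash | 10.0 | 44.5 | 30.2 |
| ash | 15.0 | 45.6 | 32.3 |

(readings scatter by 0.3 percentage points)

- free catalyst is single-handed; left-handed substrate and right-handed substrate are mirror images of each other, charged as a racemate, each of them at the stated concentration
- the earlier runs were read with a standard deviation of 0.3 percentage points
- an excess is the difference of the two amounts in percent of their sum
- "hardly changes" means that all values lie within two and a half points (for a concentration: within two and a half percent of the largest)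

- excess of left-handed product over right-handed product at the end for delta, theta, alpha, eta, zeta, in this order
- the shape of the row from first to last (falls all the way / falls, then rises / hardly changes / rises, then falls / rises all the way)

The runs are not one-step. After 1.33 h, alder has product equal to 14.9% of its partner charge and ash 14.0%, from charges of 0.037 M and 0.22 M. We therefore read the rate as pseudo-first-order in partner. By the last reading alder has product equal to 43.2% of its partner charge and ash 35.4%. We call this share, product at the end over partner charged, the partner yield Y.

A straight line in charge through those two readings puts Y at 43.5% for delta and 38.4% for zeta. Our reckoning then gives product at 13.1% of the substrates charged in delta and 57.6% in zeta. The excess at the last reading goes from 31.2% in alder to 17.1% in ash, each carrying the scatter of the readings, while product rises. So your hunch stands, and we expect the row to fall.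

The forecast reads the runs thus: “partner is the limiting reagent, and time is not”. It gives 35%, 33%, 32%, 29% and 24%, so the row falls all the way. Its zeta conversions are 37 and 22 percent, beside our total of 57.6%.

The simulation gives 35.6%, 34.5%, 33.8%, 30.8% and 25.9%, so the row falls all the way, and the forecast stands within its margin.

free catalyst + left-handed substrate ⇌ catalyst intermediate A (K = 38.2 M⁻¹, k = 35.2 M⁻¹ min⁻¹); free catalyst + right-handed substrate ⇌ catalyst intermediate B (K = 48.0 M⁻¹, k = 8.93 M⁻¹ min⁻¹); partner + catalyst intermediate A → free catalyst + left-handed product (k = 1.89 M⁻¹ min⁻¹); partner + catalyst intermediate B → free catalyst + right-handed product (k = 0.712 M⁻¹ min⁻¹); partner → decomposed reagent (k = 0.00311 min⁻¹) In delta, both product steps and the decomposition of partner ran side by side while partner lasted, and at 15.0 h 0.707% of the partner remained, with 0.0167 M of decomposed reagent and Y at 43.5%, beside 43.2% in alder. In zeta, the same steps left 1.19% of the partner at 15.0 h, with Y at 39.2%, beside the 38.4% we had drawn, and 0.0895 M of decomposed reagent.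

The data are simulated with constants of no real substance.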